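## Retrosynthetic overview

1. Target 27 ⇐ acylation of the C3 alcohol 25 with (R)-2-methylbutanoic acid ⇐ desilylation ⇐ α-methylenation of lactone 21.
2. Lactone 21 ⇐ Evans–Tishchenko reaction of β-hydroxy ketone 15 with epoxy aldehyde 19: sets C6, installs the C8 ester and closes the γ-lactone (third ring).
3. 15 ⇐ 14 ⇐ divinyl carbinol 10 by a one-flask anionic oxy-Cope ring expansion / C7 alkylation / epoxidation: the ten-membered carbocycle and the 1,10-oxirane (first and second ring) form together.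
4. 10 ⇐ enone 4 (three steps from (S)-carvone) + (Z)-alkoxyvinyllithium 9; every ring stereocentre derives from carvone by chirality transfer.
5. The side-chain oxirane is made separately by Sharpless epoxidation of (Z)-2-methylbut-2-en-1-ol (from angelic acid).

Assumption: the SMILES is read literally, so C3 carries the (R)-2-methylbutanoate and C8 the (2R,3R)-2,3-epoxy-2-methylbutanoate. Germacranolide numbering is used for the ten-membered compounds (C1–C10 ring, C11–C13 lactone carbons, C14 on C10, C15 on C4, α = face of H-7).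

The stereochemical outcomes of steps 7 and 12 are predictions from transition-state models and have not been tested.

## Route

Step 1
Reactants: 1 (S)-(+)-carvone
Product: 2 (1S,5S)-cis-carveol
Conditions: NaBH4, CeCl3·7H2O, MeOH, −78 → 0 °C
Reagents that add atoms: none
Why: Luche reduction gives clean 1,2-reduction, and axial hydride delivery to the enone (isopropenyl equatorial) places the new hydroxyl cis to the isopropenyl group (C1 = S, the future C3 oxygen).

Step 2
Reactants: 2 (1S,5S)-cis-carveol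
Product: 3 (1S,5S)-cis-carveol tert-butyldimethylsilyl ether
Conditions: TBSCl, imidazole, DMF, 23 °C
Reagents that add atoms: tert-butyldimethylsilyl chloride, CC(C)(C)[Si](C)(C)Cl
Why: Imidazole-promoted silylation protects the secondary alcohol through the organolithium, amide-base and oxidation steps without touching a stereocentre.

Step 3
Reactants: 3 (1S,5S)-cis-carveol tert-butyldimethylsilyl ether
Product: 4 (4S,6S)-4-(tert-butyldimethylsilyloxy)-3-methyl-6-(prop-1-en-2-yl)cyclohex-2-en-1-one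
Conditions: CrO3, 3,5-dimethylpyrazole, CH2Cl2, −20 °C
Reagents that add atoms: chromium trioxide, O=[Cr](=O)=O
Why: Chromium trioxide–dimethylpyrazole allylic oxidation converts the only ring allylic methylene into the conjugated ketone, giving the enone with carbonyl and oxygen transposed relative to carvone; both stereocentres are untouched.

Step 4
Reactants: 5 4-methoxybenzyl alcohol
Product: 6 4-methoxybenzyl vinyl ether
Conditions: vinyl acetate, [Ir(cod)Cl]2 (1 mol %), Na2CO3, toluene, 100 °C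
Reagents that add atoms: vinyl acetate, C=COC(C)=O
Why: Iridium-catalysed transfer vinylation (alkoxide insertion into vinyl acetate, then β-acetate elimination) makes the vinyl ether directly from the alcohol.

Step 5
Reactants: 6 4-methoxybenzyl vinyl ether
Product: 8 (Z)-1-bromo-2-(4-methoxybenzyloxy)ethene, via dibromo ether 7 (not isolated)
Conditions: Br2, CH2Cl2, −78 °C; then i-Pr2NEt, −78 → 23 °C
Reagents that add atoms: bromine, BrBr
Why: Bromine addition to the enol ether followed by amine-induced dehydrobromination through the oxocarbenium ion gives the β-bromovinyl ether, mainly as the Z isomer as for the ethyl analogue; the minor E isomer is removed by chromatography.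

Step 6
Reactants: 8 (Z)-1-bromo-2-(4-methoxybenzyloxy)ethene; 4 (4S,6S)-4-(tert-butyldimethylsilyloxy)-3-methyl-6-(prop-1-en-2-yl)cyclohex-2-en-1-one
Product: 10 (1S,4S,6S)-1-[(Z)-2-(4-methoxybenzyloxy)ethenyl]-4-(tert-butyldimethylsilyloxy)-3-methyl-6-(prop-1-en-2-yl)cyclohex-2-en-1-ol, via vinyllithium 9 (not isolated)
Conditions: 8, t-BuLi (2.0 equiv), Et2O, −78 °C; then 4, THF, −78 °C; H2O
Reagents that add atoms: none
Why: Bromine–lithium exchange with retention gives the oxygen-chelated (Z)-alkenyllithium, which adds 1,2 to the enone on the face opposite both the isopropenyl and the silyloxy group, giving the trans-1,2-dialkenyl carbinol (new centre S) needed for a chair rearrangement.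

Step 7
Reactants: 10 (1S,4S,6S)-1-[(Z)-2-(4-methoxybenzyloxy)ethenyl]-4-(tert-butyldimethylsilyloxy)-3-methyl-6-(prop-1-en-2-yl)cyclohex-2-en-1-ol
Product: 14 N-methoxy-N-methylamide of (4Z)-1β,10α-epoxy-3β-(tert-butyldimethylsilyloxy)-8β-(4-methoxybenzyloxy)-6-oxo-13-norgermacr-4-en-12-oic acid (7α-H), via potassium alkoxide 11 (not isolated), via potassium enolate 12 (not isolated), via dienone amide 13 (not isolated)
Conditions: KN(SiMe3)2 (1.1 equiv), 18-crown-6, THF, −78 → 0 °C; BrCH2C(O)N(OMe)Me, −78 °C; then mCPBA, NaHCO3, CH2Cl2, −20 → 0 °C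
Reagents that add atoms: 2-bromo-N-methoxy-N-methylacetamide, BrCC(=O)N(C)OC; 3-chloroperoxybenzoic acid, OOC(=O)c1cccc(Cl)c1
Why: The anionic oxy-Cope rearrangement through a chair transition state (both ring bonds equatorial, the Z-alkoxy group axial and bridged to the alkoxide by potassium) forms the ten-membered ring with the E-1(10) alkene, the retained Z-4,5 alkene and C8 = R by chirality transfer; the regiodefined enolate is then C-alkylated on its outward face (C7 = R) and the peracid (Prilezhaev epoxidation) attacks the outward face of the new E-alkene in the conformer delivered by the rearrangement (1R,10R), so carbocycle and oxirane arise in one operation.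

Step 8
Reactants: 14 N-methoxy-N-methylamide of (4Z)-1β,10α-epoxy-3β-(tert-butyldimethylsilyloxy)-8β-(4-methoxybenzyloxy)-6-oxo-13-norgermacr-4-en-12-oic acid
Product: 15 N-methoxy-N-methylamide of (4Z)-1β,10α-epoxy-3β-(tert-butyldimethylsilyloxy)-8β-hydroxy-6-oxo-13-norgermacr-4-en-12-oic acid
Conditions: DDQ, CH2Cl2/pH 7 buffer, 0 °C
Reagents that add atoms: none
Why: Oxidative cleavage of the 4-methoxybenzyl ether frees the C8 hydroxyl under neutral conditions that spare the silyl ether, oxirane and enone; the Weinreb amide cannot lactonise onto the new hydroxyl as an ester would.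

Step 9
Reactants: 16 angelic acid
Product: 17 (Z)-2-methylbut-2-en-1-ol
Conditions: LiAlH4, Et2O, 0 → 23 °C
Reagents that add atoms: none
Why: Hydride reduction of the carboxylic acid gives the allylic alcohol with the Z geometry retained.

Step 10
Reactants: 17 (Z)-2-methylbut-2-en-1-ol
Product: 18 (2S,3R)-2,3-epoxy-2-methylbutan-1-ol
Conditions: Ti(OiPr)4 (10 mol %), L-(+)-diethyl tartrate (12 mol %), t-BuOOH, 4 Å MS, CH2Cl2, −20 °C
Reagents that add atoms: tert-butyl hydroperoxide, CC(C)(C)OO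
Why: Sharpless asymmetric epoxidation with L-(+)-tartrate delivers oxygen to the enantioface that gives the (2S,3R) epoxy alcohol, i.e. the (2R,3R) configuration once C1 is oxidised.

Step 11
Reactants: 18 (2S,3R)-2,3-epoxy-2-methylbutan-1-ol
Product: 19 (2R,3R)-2,3-epoxy-2-methylbutanal
Conditions: Dess–Martin periodinane, NaHCO3, CH2Cl2, 0 °C
Reagents that add atoms: none
Why: Dess–Martin oxidation gives the aldehyde under buffered conditions; the α-carbon is quaternary, so no centre can epimerise.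

Step 12
Reactants: 15 N-methoxy-N-methylamide of (4Z)-1β,10α-epoxy-3β-(tert-butyldimethylsilyloxy)-8β-hydroxy-6-oxo-13-norgermacr-4-en-12-oic acid; 19 (2R,3R)-2,3-epoxy-2-methylbutanal
Product: 21 (4Z)-1β,10α-epoxy-3β-(tert-butyldimethylsilyloxy)-8β-[(2R,3R)-2,3-epoxy-2-methylbutanoyloxy]-13-norgermacr-4-en-6α,12-olide, via hydroxy amide 20 (not isolated)
Conditions: 19 (5 equiv), SmI2 (0.3 equiv), THF, −10 °C; then 23 °C
Reagents that add atoms: none
Why: In the Evans–Tishchenko reaction the samarium-bound hemiacetal of the C8 hydroxyl and 19 delivers hydride to the C6 ketone through a six-membered chair, giving the 1,3-anti 6α-alcohol (C6 = R) while the aldehyde becomes the C8 ester; the trivalent samarium alkoxide at C6 then closes the trans-fused γ-lactone on the Weinreb amide.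

Step 13
Reactants: 21 (4Z)-1β,10α-epoxy-3β-(tert-butyldimethylsilyloxy)-8β-[(2R,3R)-2,3-epoxy-2-methylbutanoyloxy]-13-norgermacr-4-en-6α,12-olide
Product: 24 (4Z)-1β,10α-epoxy-3β-(tert-butyldimethylsilyloxy)-8β-[(2R,3R)-2,3-epoxy-2-methylbutanoyloxy]germacra-4,11(13)-dien-6α,12-olide, via Mannich base 22 (not isolated), via ammonium iodide 23 (not isolated)
Conditions: LiN(iPr)2, THF, −78 °C; Me2N=CH2 I, −78 → 0 °C; then MeI, MeOH, 23 °C; NaHCO3 (aq), CH2Cl2
Reagents that add atoms: dimethylmethylideneammonium iodide (Eschenmoser's salt), C=[N+](C)C.[I-]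
Why: Mannich reaction of the lactone enolate with Eschenmoser's salt, quaternisation and E1cB elimination install the exocyclic methylene; the lactone CH2 is the only enolisable position because the C8 ester has no α-hydrogen, and C7 is not affected.

Step 14
Reactants: 24 (4Z)-1β,10α-epoxy-3β-(tert-butyldimethylsilyloxy)-8β-[(2R,3R)-2,3-epoxy-2-methylbutanoyloxy]germacra-4,11(13)-dien-6α,12-olide
Product: 25 (4Z)-1β,10α-epoxy-3β-hydroxy-8β-[(2R,3R)-2,3-epoxy-2-methylbutanoyloxy]germacra-4,11(13)-dien-6α,12-olide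
Conditions: Bu4NF, AcOH, THF, 0 → 23 °C
Reagents that add atoms: none
Why: Acetic acid-buffered fluoride desilylation frees the C3 hydroxyl without opening the oxiranes or adding to the α-methylene lactone.

Step 15
Reactants: 25 (4Z)-1β,10α-epoxy-3β-hydroxy-8β-[(2R,3R)-2,3-epoxy-2-methylbutanoyloxy]germacra-4,11(13)-dien-6α,12-olide; 26 (R)-2-methylbutanoic acid
Product: 27 (4Z)-1β,10α-epoxy-3β-[(2R)-2-methylbutanoyloxy]-8β-[(2R,3R)-2,3-epoxy-2-methylbutanoyloxy]germacra-4,11(13)-dien-6α,12-olide (CNP0265335.1)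
Conditions: EDC·HCl, DMAP (0.2 equiv), CH2Cl2, 0 → 23 °C
Reagents that add atoms: none
Why: Steglich esterification acylates the allylic C3 hydroxyl with retention at C3, and the low temperature with sub-stoichiometric DMAP limits α-epimerisation of the acid.

## Compound list

1 | (S)-(+)-carvone | CC(=C)[C@H]1CC=C(C)C(=O)C1 | starting material
2 | (1S,5S)-cis-carveol | CC(=C)[C@H]1CC=C(C)[C@@H](O)C1 | intermediate
3 | (1S,5S)-cis-carveol tert-butyldimethylsilyl ether | CC(=C)[C@H]1CC=C(C)[C@@H](O[Si](C)(C)C(C)(C)C)C1 | intermediate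
4 | (4S,6S)-4-(tert-butyldimethylsilyloxy)-3-methyl-6-(prop-1-en-2-yl)cyclohex-2-en-1-one | CC(=C)[C@H]1C(=O)C=C(C)[C@@H](O[Si](C)(C)C(C)(C)C)C1 | intermediate
5 | 4-methoxybenzyl alcohol | COc1ccc(CO)cc1 | starting material
6 | 4-methoxybenzyl vinyl ether | C=COCc1ccc(OC)cc1 | intermediate
7 | 1-[(1,2-dibromoethoxy)methyl]-4-methoxybenzene (racemic, not isolated) | BrCC(Br)OCc1ccc(OC)cc1 | intermediate
8 | (Z)-1-bromo-2-(4-methoxybenzyloxy)ethene | Br/C=C\OCc1ccc(OC)cc1 | intermediate
9 | (Z)-2-(4-methoxybenzyloxy)vinyllithium (not isolated) | [Li]/C=C\OCc1ccc(OC)cc1 | intermediate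
10 | (1S,4S,6S)-1-[(Z)-2-(4-methoxybenzyloxy)ethenyl]-4-(tert-butyldimethylsilyloxy)-3-methyl-6-(prop-1-en-2-yl)cyclohex-2-en-1-ol (hydroxyl cis to isopropenyl and silyloxy) | CC(=C)[C@H]1[C@](O)(/C=C\OCc2ccc(OC)cc2)C=C(C)[C@@H](O[Si](C)(C)C(C)(C)C)C1 | intermediate
11 | potassium alkoxide of 10 (not isolated) | CC(=C)[C@H]1[C@]([O-])(/C=C\OCc2ccc(OC)cc2)C=C(C)[C@@H](O[Si](C)(C)C(C)(C)C)C1.[K+] | intermediate
12 | potassium enolate (C6–O, C6=C7) of the (1(10)E,4Z)-3β-silyloxy-8β-(4-methoxybenzyloxy)cyclodecadienone (not isolated) | [K+].[O-]/C1=C\[C@H](OCc2ccc(OC)cc2)C/C(C)=C/C[C@H](O[Si](C)(C)C(C)(C)C)/C(C)=C\1 | intermediate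
13 | N-methoxy-N-methylamide of (1(10)E,4Z)-3β-(tert-butyldimethylsilyloxy)-8β-(4-methoxybenzyloxy)-6-oxo-13-norgermacra-1(10),4-dien-12-oic acid, 7α-H (not isolated) | O=C1/C=C(/C)[C@@H](O[Si](C)(C)C(C)(C)C)C/C=C(\C)C[C@@H](OCc2ccc(OC)cc2)[C@H]1CC(=O)N(C)OC | intermediate
14 | N-methoxy-N-methylamide of (4Z)-1β,10α-epoxy-3β-(tert-butyldimethylsilyloxy)-8β-(4-methoxybenzyloxy)-6-oxo-13-norgermacr-4-en-12-oic acid, 7α-H | O=C1/C=C(/C)[C@@H](O[Si](C)(C)C(C)(C)C)C[C@H]2O[C@]2(C)C[C@@H](OCc2ccc(OC)cc2)[C@H]1CC(=O)N(C)OC | intermediate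
15 | N-methoxy-N-methylamide of (4Z)-1β,10α-epoxy-3β-(tert-butyldimethylsilyloxy)-8β-hydroxy-6-oxo-13-norgermacr-4-en-12-oic acid, 7α-H | O=C1/C=C(/C)[C@@H](O[Si](C)(C)C(C)(C)C)C[C@H]2O[C@]2(C)C[C@@H](O)[C@H]1CC(=O)N(C)OC | intermediate
16 | angelic acid, (Z)-2-methylbut-2-enoic acid | C/C=C(/C)C(=O)O | starting material
17 | (Z)-2-methylbut-2-en-1-ol | C/C=C(/C)CO | intermediate
18 | (2S,3R)-2,3-epoxy-2-methylbutan-1-ol | OC[C@]1(C)O[C@@H]1C | intermediate
19 | (2R,3R)-2,3-epoxy-2-methylbutanal | O=C[C@]1(C)O[C@@H]1C | intermediate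
20 | N-methoxy-N-methylamide of (4Z)-1β,10α-epoxy-3β-(tert-butyldimethylsilyloxy)-8β-[(2R,3R)-2,3-epoxy-2-methylbutanoyloxy]-6α-hydroxy-13-norgermacr-4-en-12-oic acid (not isolated) | O[C@@H]1/C=C(/C)[C@@H](O[Si](C)(C)C(C)(C)C)C[C@H]2O[C@]2(C)C[C@@H](OC(=O)[C@]2(C)O[C@@H]2C)[C@H]1CC(=O)N(C)OC | intermediate
21 | (4Z)-1β,10α-epoxy-3β-(tert-butyldimethylsilyloxy)-8β-[(2R,3R)-2,3-epoxy-2-methylbutanoyloxy]-13-norgermacr-4-en-6α,12-olide | C1C(=O)O[C@@H]2/C=C(/C)[C@@H](O[Si](C)(C)C(C)(C)C)C[C@H]3O[C@]3(C)C[C@@H](OC(=O)[C@]3(C)O[C@@H]3C)[C@@H]12 | intermediate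
22 | 11-(dimethylaminomethyl) derivative of 21, C11 epimer mixture (not isolated) | CN(C)CC1C(=O)O[C@@H]2/C=C(/C)[C@@H](O[Si](C)(C)C(C)(C)C)C[C@H]3O[C@]3(C)C[C@@H](OC(=O)[C@]3(C)O[C@@H]3C)[C@@H]12 | intermediate
23 | 11-(trimethylammoniomethyl) iodide of 21, C11 epimer mixture (not isolated) | C[N+](C)(C)CC1C(=O)O[C@@H]2/C=C(/C)[C@@H](O[Si](C)(C)C(C)(C)C)C[C@H]3O[C@]3(C)C[C@@H](OC(=O)[C@]3(C)O[C@@H]3C)[C@@H]12.[I-] | intermediate
24 | (4Z)-1β,10α-epoxy-3β-(tert-butyldimethylsilyloxy)-8β-[(2R,3R)-2,3-epoxy-2-methylbutanoyloxy]germacra-4,11(13)-dien-6α,12-olide | C=C1C(=O)O[C@@H]2/C=C(/C)[C@@H](O[Si](C)(C)C(C)(C)C)C[C@H]3O[C@]3(C)C[C@@H](OC(=O)[C@]3(C)O[C@@H]3C)[C@@H]12 | intermediate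
25 | (4Z)-1β,10α-epoxy-3β-hydroxy-8β-[(2R,3R)-2,3-epoxy-2-methylbutanoyloxy]germacra-4,11(13)-dien-6α,12-olide | C=C1C(=O)O[C@@H]2/C=C(/C)[C@@H](O)C[C@H]3O[C@]3(C)C[C@@H](OC(=O)[C@]3(C)O[C@@H]3C)[C@@H]12 | intermediate
26 | (R)-2-methylbutanoic acid | CC[C@@H](C)C(=O)O | starting material
27 | CNP0265335.1, (4Z)-1β,10α-epoxy-3β-[(2R)-2-methylbutanoyloxy]-8β-[(2R,3R)-2,3-epoxy-2-methylbutanoyloxy]germacra-4,11(13)-dien-6α,12-olide | C=C1C(=O)O[C@@H]2/C=C(/C)[C@@H](OC(=O)[C@H](C)CC)C[C@H]3O[C@]3(C)C[C@@H](OC(=O)[C@]3(C)O[C@@H]3C)[C@@H]12 | target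

## Step count and risks

Total step count: 15. Longest linear sequence: 10 steps (steps 1, 2, 3, 6, 7, 8, 12, 13, 14, 15, from (S)-carvone).

The three steps most likely to fail:

Step 3. The silyloxy-bearing methine and the isopropenyl group are competing sites for the chromium oxidant. The fallback sets out from 2 and comes back at 4. Hydroxyl-directed epoxidation of 2 (VO(acac)2, t-BuOOH) gives the syn epoxy alcohol F1, which is silylated (TBSCl, imidazole) to the epoxy silyl ether F2. Sodium phenylselenide (PhSeSePh, NaBH4, EtOH) opens the oxirane at its secondary carbon to the hydroxy selenide F3. H2O2 oxidises it to the selenoxide F4, which undergoes syn elimination to the tertiary allylic alcohol F5. Pyridinium chlorochromate, (C5H5NH)[CrO3Cl], then effects the oxidative 1,3-transposition to enone 4.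

Step 7. The rearrangement may partly go through a boat, the β-alkoxy enolate may lose the 4-methoxybenzyloxy group, and the peracid may not discriminate the alkene faces once the ring relaxes. The fallback sets out from 13 and comes back at 14. The sequence is stopped after the alkylation and 13 is isolated. It is then epoxidised under reagent control with the D-fructose-derived Shi ketone and KHSO5 (as 2KHSO5·KHSO4·K2SO4, K2CO3 buffer, MeCN/dimethoxymethane/H2O, 0 °C), so the chiral dioxirane rather than the ring conformation selects the face. This makes no compound outside the list: none F0.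

Step 12. The hindered epoxy aldehyde may form the hemiacetal slowly, and retro-aldol or elimination of 15 can compete. The fallback sets out from 15 and comes back at 21. Hydroxyl-directed reduction with Me4NBH(OAc)3 (AcOH/MeCN, −30 °C) gives the anti diol F6. Mild lactonisation (pyridinium p-toluenesulfonate, 23 °C) gives the 8β-hydroxy lactone F7; this relies on the C6 hydroxyl closing in preference to the C8 hydroxyl, which is itself uncertain. Separately, 18 is oxidised (RuCl3 cat., NaIO4) to (2R,3R)-2,3-epoxy-2-methylbutanoic acid F8. F8 is esterified onto F7 (2,4,6-trichlorobenzoyl chloride, Et3N, DMAP) to give 21.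

Further compounds

F1 | step 3 | 2,3-epoxide of cis-carveol with the oxirane oxygen on the hydroxyl face | CC(=C)[C@H]1C[C@H]2O[C@@]2(C)[C@@H](O)C1
F2 | step 3 | tert-butyldimethylsilyl ether of F1 | CC(=C)[C@H]1C[C@H]2O[C@@]2(C)[C@@H](O[Si](C)(C)C(C)(C)C)C1
F3 | step 3 | hydroxy selenide (tertiary C2 hydroxyl, C3 phenylselanyl trans to it) | CC(=C)[C@H]1C[C@H]([Se]c2ccccc2)[C@@](C)(O)[C@@H](O[Si](C)(C)C(C)(C)C)C1
F4 | step 3 | selenoxide of F3 (selenium configuration not defined) | CC(=C)[C@H]1C[C@H]([Se+]([O-])c2ccccc2)[C@@](C)(O)[C@@H](O[Si](C)(C)C(C)(C)C)C1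
F5 | step 3 | tertiary allylic alcohol, 6-(tert-butyldimethylsilyloxy)-1-methyl-4-(prop-1-en-2-yl)cyclohex-2-en-1-ol | CC(=C)[C@H]1C=C[C@@](C)(O)[C@@H](O[Si](C)(C)C(C)(C)C)C1
F0 | step 7 | none | none
F6 | step 12 | N-methoxy-N-methylamide of (4Z)-1β,10α-epoxy-3β-(tert-butyldimethylsilyloxy)-6α,8β-dihydroxy-13-norgermacr-4-en-12-oic acid | O[C@@H]1/C=C(/C)[C@@H](O[Si](C)(C)C(C)(C)C)C[C@H]2O[C@]2(C)C[C@@H](O)[C@H]1CC(=O)N(C)OC
F7 | step 12 | (4Z)-1β,10α-epoxy-3β-(tert-butyldimethylsilyloxy)-8β-hydroxy-13-norgermacr-4-en-6α,12-olide | C1C(=O)O[C@@H]2/C=C(/C)[C@@H](O[Si](C)(C)C(C)(C)C)C[C@H]3O[C@]3(C)C[C@@H](O)[C@@H]12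
F8 | step 12 | (2R,3R)-2,3-epoxy-2-methylbutanoic acid | OC(=O)[C@]1(C)O[C@@H]1C
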